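Ask first whether slowness will matter in this flask, and read the answer from the two earlier runs.

| flask | substrate | reagent | remark | time |
|---|---|---|---|---|
| autumn | 0.050 M (fed, over 30 min) | 0.020 M | run made earlier; the fed solution adds 0.20 times the starting volume |  |
| midnight | 0.050 M (fed, over 30 min) | 0.080 M | run made earlier; the fed solution adds 0.20 times the starting volume |  |
| flask | 0.050 M (fed, over 30 min) | 0.0400 M | the fed solution adds 0.20 times the starting volume | 8.0 h |

| run | time / h | target / % | isomer of the product / % |
|---|---|---|---|
| autumn | 0.500 | 7.1 | 21.4 |
| autumn | 1.33 | 9.5 | 28.3 |
| autumn | 2.50 | 10.8 | 28.2 |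
| autumn | 4.00 | 10.6 | 29.9 |
| autumn | 6.00 | 12.2 | 29.9 |
| autumn | 8.00 | 10.2 | 29.2 |
| autumn | 10.0 | 10.6 | 27.5 |
| midnight | 0.833 | 24.9 | 70.6 |
| midnight | 1.33 | 28.3 | 70.8 |
| midnight | 2.00 | 27.2 | 73.0 |
| midnight | 2.50 | 27.6 | 72.3 |
| midnight | 4.00 | 28.9 | 72.0 |
| midnight | 6.00 | 26.9 | 72.3 |
| midnight | 10.0 | 28.4 | 71.5 |

(standard deviation of a reading: 1 percentage point)

- which holds at 8.0 h: what has brought the reaction to rest, or that it has not come to rest (the reagent has run out first / all of the substrate has reacted / it is still moving)
- the target standing at 8.0 h, as a percentage of the substrate charged
- the isomer of the product standing at 8.0 h, as a percentage of the substrate charged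

- charges are per starting volume, the dose included; the dosed solution carries all of it
- the reaction counts as stopped when no species that holds the substrate changes by six tenths of a point or more over the second half of the time

Turn the time first. By hand, a longer run gives more product while the reaction is still moving. The autumn run, however, reads isomer of the product at 28.2% after 2.50 h and 29.2% after 8.00 h, a gap the size of the scatter.

Turn the reagent next. By hand, if one reagent takes one substrate and the reagent is the smaller charge, product stops at the ration e, the reagent charge over the substrate charge. For the autumn run e is 40.0%, and target and isomer together read 39.4% after 8.00 h. The midnight run, with reagent above substrate, reads 99.9% after 10.0 h.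

Now look at the split, the selectivity. By hand, more reagent might shift it, so define s, the target's share of target and isomer together. Pooled from 2.50 h on, the midnight run gives s = 28.0%. The autumn run, pooled from 2.50 h on, reads 27.3%.

In the flask the reagent is the limiting reagent, with e = 80.0%. My own reckoning, s times e, gives target 22.4% and isomer 57.6%. The forecast says the reagent has run out first, with target 22.1% and isomer 57.6%, and calls the stop close: “so it has stopped, though this is borderline”.

In the flask the reagent has run out first, with 0% of the reagent left after 8.00 h, target 22.0% and isomer 57.6%.

    substrate + reagent → target (k = 0.840 M⁻¹ min⁻¹)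
    substrate + reagent → isomer of the product (k = 2.20 M⁻¹ min⁻¹)
    substrate + reagent → second isomer (k = 0.0140 M⁻¹ min⁻¹)

Over the second half of the time no species that holds the substrate moves in the flask by more than 0.055 percentage points. The target's share of target and isomer together stands in the flask at 27.6%. Now carry s to the neighbouring flask with 0.20 M of substrate and the same reagent, where e is 20.0%. There s times e gives 5.59% of target, and that flask stands at 5.50%.

All runs are simulated for an exercise.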